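What I looked at first was the leftover: after 40.0 h the autumn run still held 71.7% of its starting material and the spring run 72.5%, although they were charged with 0.67 M and 1.5 M.

| flask | starting material | gas phase | remark | time |
|---|---|---|---|---|
| autumn | 0.67 M | 120 mM (held) | run made earlier |  |
| spring | 1.5 M | 120 mM (held) | run made earlier |  |
| flask | 1.0 M | 120 mM (held) |  | 2.5 d |

- autumn (time / h: target / %, crystals / %, starting material / %): 5.00: 2.1, 0.4, 98.2; 12.0: 7.3, 3.0, 91.6; 25.0: 14.0, 10.3, 81.5; 40.0: 22.3, 18.5, 71.7
- spring (time / h: target / %, crystals / %, starting material / %): 3.00: 0.8, 0, 98.1; 6.00: 3.1, 0.3, 96.8; 15.0: 8.8, 5.1, 89.4; 40.0: 21.3, 18.5, 72.5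

(readings scatter by 0.5 percentage points)

- a species is counted by the starting material in it: one side product counts as two
- amounts and yields of target count crystals too
- given per volume of solution although it is solid: crystals
- at the start none of the gas is dissolved
- what may be going on: crystals <-> target; starting material + dissolved gas -> target; starting material + target -> side product; gas phase <-> dissolved gas

- target and crystals together at 2.5 d, in percent of the starting material charged
- concentration of dissolved gas in solution at 2.5 d, in percent of saturation

A percentage leftover that ignores the charge suggested a pseudo-first-order loss, so I treated c(dissolved gas) as constant and folded the reading and the times into one number: D, the natural logarithm of the factor by which the starting material falls over the asked time, 0.499 from the autumn run. The flask should then keep 60.7%.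

Was one number enough? For the leftover, yes: the spring run gives 0.482, and the autumn reading at 25.0 h gives 0.491. The early spring reading at 6.00 h runs lower, 0.325, and the solution starts without gas. For y, no: the loss splits, and in the autumn run 0.788 of it stood as target, crystals counted, at 40.0 h. With that share held, I reckoned y at 31.0%. I committed to no figure for the gas: the leftovers of the two runs at 40.0 h differ by 0.8 percentage points, against a scatter of 0.5 points on each reading.

The forecast gave 31% and 93%, holding that “Dissolved gas therefore barely depends on loading”.

The flask gave y = 30.7% and 92.0% of saturation.

    crystals ⇌ target, rate k1*(cs1 - [target]) while solid is left; crystals form when [target] > cs1 (solubility = 27.0 mM, k = 6.96 × 10⁻⁴ s⁻¹)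
    starting material + dissolved gas → target (k = 1.96 × 10⁻⁵ L mol⁻¹ s⁻¹)
    starting material + target → side product (k = 9.11 × 10⁻⁶ L mol⁻¹ s⁻¹)
    gas phase ⇌ dissolved gas, rate k4*(csat - [dissolved gas]) (kL = 1.39 × 10⁻⁴ s⁻¹)

In the flask, dissolved gas had reached 85.0% of saturation by 0.250 d and 89.9% by 1.25 d. For the same flask read at 10 d, D scales with time to 2.00, which leaves 13.6% of the starting material; that reading held 12%.

The numbers in the tables were generated by integration for substances that don't exist; the scatter is artificial.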